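The route rests on cutting ring C of the flavanone half away from its phloroglucinol ring A at O1–C8a and C4–C4a. Ring A bears oxygen at C5, beside C4a, so it maps onto 3,5-bis(benzyloxy)benzyne, in which that alkoxy group sends a nucleophile to the remote aryne carbon. The precursor is the lithium alkoxide of an enantiopure anti-aldol Weinreb amide that already holds C2, C3 and the whole benzyl-protected genkwanin unit. Its oxygen adds to the aryne. The ortho aryllithium so formed acylates itself on the amide, which closes ring C in one operation without touching either stereocentre. Hydrogenolysis of five benzyl ethers ends the synthesis.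

Key step: step 9

Remark: the SMILES descriptors translate to (2S,3R), the trans-2,3-diaryl chroman-4-one. The locants O1, C2, C3, C4, C4a, C5 and C8a refer to the flavanone half. Compounds 1, 3, 6, 10 and 14 are taken as commercial. Ar1 stands for the 2-(benzyloxy)-5-[5-(benzyloxy)-7-methoxy-4-oxo-4H-chromen-2-yl]phenyl group.

Step 1
Reactants: 1 1-(2,6-dihydroxy-4-methoxyphenyl)ethanone
Product: 2 1-[2-(benzyloxy)-6-hydroxy-4-methoxyphenyl]ethanone
Conditions: BnBr (1.05 equiv), K2CO3, acetone, reflux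
Reagents that add atoms: benzyl bromide, BrCc1ccccc1
Why: Williamson ether synthesis in which, after the first alkylation, the remaining phenol is held in a hydrogen bond to the ketone and is much less nucleophilic, so the monoether should be the main product.

Step 2
Reactants: 2 1-[2-(benzyloxy)-6-hydroxy-4-methoxyphenyl]ethanone; 3 4-(benzyloxy)-3-bromobenzaldehyde
Product: 4 (E)-1-[2-(benzyloxy)-6-hydroxy-4-methoxyphenyl]-3-[4-(benzyloxy)-3-bromophenyl]prop-2-en-1-one
Conditions: KOH (aq), EtOH, rt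
Reagents that add atoms: none
Why: Claisen–Schmidt condensation of a methyl ketone with a non-enolisable aldehyde, in which E1cB loss of water should give the E-enone while the aryl bromide and the benzyl ethers are inert to aqueous base.

Step 3
Reactants: 4 the 2'-hydroxychalcone of step 2
Product: 5 5-(benzyloxy)-2-[4-(benzyloxy)-3-bromophenyl]-7-methoxy-4H-chromen-4-one
Conditions: I2 (10 mol %), DMSO, 130 °C
Reagents that add atoms: none
Why: Iodine-catalysed oxidative cyclisation of a 2'-hydroxychalcone (oxa-Michael closure, α-iodination, loss of HI, DMSO re-oxidising HI to I2), a standard flavone synthesis that should leave the aryl bromide, the methyl ether and the benzyl ethers in place.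

Step 4
Reactants: 5 the 3'-bromoflavone of step 3; 6 (S)-3-acetyl-4-benzyloxazolidin-2-one
Product: 9 (S)-4-benzyl-3-[(Ar1)acetyl]oxazolidin-2-one, via lithium enolate 7 (not isolated), via chlorozinc enolate 8 (not isolated)
Conditions: 6, LiN(SiMe3)2, THF, –78 °C; ZnCl2, –78 °C to rt; then 5, Pd(dba)2 (5 mol %), P(t-Bu)3 (5 mol %), THF, 50 °C
Reagents that add atoms: lithium hexamethyldisilazide, [Li]N([Si](C)(C)C)[Si](C)(C)C (lithium of 7); zinc dichloride, Cl[Zn]Cl (zinc and chlorine of 8)
Why: Negishi-type palladium-catalysed α-arylation of a zinc enolate, known for esters, amides and oxazolidinone imides, in which the weakly basic zinc enolate should spare the flavone carbonyl and stop after one arylation, the auxiliary stereocentre taking no part.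

Step 5
Reactants: 9 (S)-4-benzyl-3-[(Ar1)acetyl]oxazolidin-2-one; 10 4-(benzyloxy)benzaldehyde
Product: 12 (S)-4-benzyl-3-{(2R,3S)-2-(Ar1)-3-[4-(benzyloxy)phenyl]-3-hydroxypropanoyl}oxazolidin-2-one, via trimethylsilyl ether 11 (not isolated)
Conditions: MgCl2 (20 mol %), Et3N, Me3SiCl, EtOAc, rt; then PPTS (cat.), MeOH, 0 °C to rt
Reagents that add atoms: chlorotrimethylsilane, C[Si](C)(C)Cl (silyl group of 11)
Why: Magnesium halide-catalysed anti-selective Evans aldol reaction, in which soft enolisation gives the magnesium-chelated Z-enolate, the non-enolisable aldehyde should approach the face away from the benzyl group of the (S)-auxiliary (the face used in alkylations of this imide) through a boat-like transition state to set 2R and 3S (anti), silylation makes the addition irreversible, and mild methanolysis frees the alcohol.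

Step 6
Reactants: 12 the anti aldol imide of step 5
Product: 13 (2R,3S)-2-(Ar1)-3-[4-(benzyloxy)phenyl]-3-hydroxy-N-methoxy-N-methylpropanamide
Conditions: MeNHOMe·HCl, AlMe3, CH2Cl2, –10 °C to rt; aq HCl (0.5 M) work-up
Reagents that add atoms: N,O-dimethylhydroxylamine hydrochloride, CNOC.Cl
Why: Aluminium amide transamination to a Weinreb amide, known to work directly on β-hydroxy imides because the aluminium alkoxide delivers the amide nitrogen to the exocyclic carbonyl, which should leave both stereocentres unchanged.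

Step 7
Reactants: 14 3,5-bis(benzyloxy)phenol
Product: 15 3,5-bis(benzyloxy)-2-iodophenol
Conditions: NIS (1.0 equiv), MeCN, 0 °C
Reagents that add atoms: N-iodosuccinimide, O=C1CCC(=O)N1I
Why: Electrophilic aromatic iodination, which should go to one of the two equivalent positions ortho to the free hydroxyl and para to a benzyloxy group rather than to the more crowded C4 between the two benzyloxy groups.

Step 8
Reactants: 15 3,5-bis(benzyloxy)-2-iodophenol
Product: 16 3,5-bis(benzyloxy)-2-iodophenyl trifluoromethanesulfonate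
Conditions: Tf2O, pyridine, CH2Cl2, 0 °C
Reagents that add atoms: trifluoromethanesulfonic anhydride, O=S(=O)(OS(=O)(=O)C(F)(F)F)C(F)(F)F
Why: O-sulfonylation of a phenol with triflic anhydride, which gives the ortho-iodoaryl triflate type of aryne precursor.

Step 9
Reactants: 13 the (2R,3S)-β-hydroxy Weinreb amide of step 6; 16 3,5-bis(benzyloxy)-2-iodophenyl trifluoromethanesulfonate
Product: 22 (2S,3R)-5,7-bis(benzyloxy)-3-(Ar1)-2-[4-(benzyloxy)phenyl]chroman-4-one, via lithium alkoxide 17 (not isolated), via lithiated triflate 18 (not isolated), via aryne 19 (not isolated), via aryllithium 20 (not isolated), via tetrahedral adduct 21 (not isolated)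
Conditions: 13, LiN(SiMe3)2 (1.0 equiv), THF, –78 °C; 16 (2 equiv); n-BuLi (2 equiv, syringe pump), –78 °C; AcOH quench at –78 °C
Reagents that add atoms: lithium hexamethyldisilazide, [Li]N([Si](C)(C)C)[Si](C)(C)C (lithium of 17, 20 and 21); n-butyllithium, [Li]CCCC (lithium of 18)
Why: Proposed new method: iodine–lithium exchange on 16 gives 18, which loses LiOTf at –78 °C to release aryne 19 beside the preformed alkoxide 17; the alkoxide oxygen adds to 19 (O1–C8a), and the resulting aryllithium 20 attacks the Weinreb carbonyl (C4–C4a) to give the chelated adduct 21, which collapses to ketone 22 only on the acidic quench. The closest known reaction types are the annulation of arynes with salicylate esters to xanthones and the ring expansion of β-lactams by arynes to 2,3-dihydroquinolin-4-ones, both heteroatom addition followed by intramolecular acyl capture, but an aliphatic β-hydroxy amide has not been shown as the partner. Ring C closes in the 6-exo-trig mode at the amide carbonyl. No stereocentre of 22 is created, since C2 and C3 come from 13 with no bond to them broken, and the extra centre at C4 of 21 vanishes on quench. The step needs regioselective addition to the unsymmetrical aryne, which the C3 benzyloxy group of 19 secures: its inductive pull distorts the triple bond so that the nucleophile attacks the remote C1 (future C8a) and the carbanion develops at C2 beside the C–O bond (future C4a, next to C5). It also needs the alkoxide to outlive retro-aldol cleavage and the product to escape C3 epimerisation and ring opening, which the lithium counter-ion, the low temperature, the poorly stabilised amide enolate as would-be leaving group and the masking of the ketone as 21 should secure, while slow addition of n-BuLi lets the fast exchange outrun attack on the flavone and amide carbonyls.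

Step 10
Reactants: 22 the pentabenzyl ether of step 9
Product: 23 (2S,3R)-5,7-dihydroxy-3-[2-hydroxy-5-(5-hydroxy-7-methoxy-4-oxo-4H-chromen-2-yl)phenyl]-2-(4-hydroxyphenyl)chroman-4-one (CNP0361110.2)
Conditions: H2 (1 atm), Pd/C (10 wt % Pd on carbon), THF/MeOH, rt
Reagents that add atoms: none
Why: Catalytic hydrogenolysis of aryl benzyl ethers under neutral conditions, which should spare the methyl ether, the flavone double bond and the C2–O1 bond when stopped after uptake of five equivalents of H2, and which offers no base or acid to epimerise C3 or open ring C.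

Compound list
1 | 1-(2,6-dihydroxy-4-methoxyphenyl)ethanone | CC(=O)c1c(O)cc(OC)cc1O | starting material
2 | 1-[2-(benzyloxy)-6-hydroxy-4-methoxyphenyl]ethanone | CC(=O)c1c(O)cc(OC)cc1OCc1ccccc1 | intermediate
3 | 4-(benzyloxy)-3-bromobenzaldehyde | O=Cc1ccc(OCc2ccccc2)c(Br)c1 | starting material
4 | (E)-1-[2-(benzyloxy)-6-hydroxy-4-methoxyphenyl]-3-[4-(benzyloxy)-3-bromophenyl]prop-2-en-1-one | COc1cc(O)c(C(=O)/C=C/c2ccc(OCc3ccccc3)c(Br)c2)c(OCc2ccccc2)c1 | intermediate
5 | 5-(benzyloxy)-2-[4-(benzyloxy)-3-bromophenyl]-7-methoxy-4H-chromen-4-one | COc1cc(OCc2ccccc2)c2c(=O)cc(-c3ccc(OCc4ccccc4)c(Br)c3)oc2c1 | intermediate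
6 | (S)-3-acetyl-4-benzyloxazolidin-2-one | CC(=O)N1C(=O)OC[C@@H]1Cc1ccccc1 | starting material
7 | lithium enolate of 6 | [Li]OC(=C)N1C(=O)OC[C@@H]1Cc1ccccc1 | intermediate
8 | chlorozinc enolate of 6 (drawn carbon-bound) | Cl[Zn]CC(=O)N1C(=O)OC[C@@H]1Cc1ccccc1 | intermediate
9 | (S)-4-benzyl-3-{[2-(benzyloxy)-5-(5-(benzyloxy)-7-methoxy-4-oxo-4H-chromen-2-yl)phenyl]acetyl}oxazolidin-2-one | COc1cc(OCc2ccccc2)c2c(=O)cc(-c3ccc(OCc4ccccc4)c(CC(=O)N4C(=O)OC[C@@H]4Cc4ccccc4)c3)oc2c1 | intermediate
10 | 4-(benzyloxy)benzaldehyde | O=Cc1ccc(OCc2ccccc2)cc1 | starting material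
11 | trimethylsilyl ether of 12 | COc1cc(OCc2ccccc2)c2c(=O)cc(-c3ccc(OCc4ccccc4)c([C@@H](C(=O)N4C(=O)OC[C@@H]4Cc4ccccc4)[C@H](O[Si](C)(C)C)c4ccc(OCc5ccccc5)cc4)c3)oc2c1 | intermediate
12 | (S)-4-benzyl-3-{(2R,3S)-2-[2-(benzyloxy)-5-(5-(benzyloxy)-7-methoxy-4-oxo-4H-chromen-2-yl)phenyl]-3-[4-(benzyloxy)phenyl]-3-hydroxypropanoyl}oxazolidin-2-one (anti aldol) | COc1cc(OCc2ccccc2)c2c(=O)cc(-c3ccc(OCc4ccccc4)c([C@@H](C(=O)N4C(=O)OC[C@@H]4Cc4ccccc4)[C@H](O)c4ccc(OCc5ccccc5)cc4)c3)oc2c1 | intermediate
13 | (2R,3S)-2-[2-(benzyloxy)-5-(5-(benzyloxy)-7-methoxy-4-oxo-4H-chromen-2-yl)phenyl]-3-[4-(benzyloxy)phenyl]-3-hydroxy-N-methoxy-N-methylpropanamide | COc1cc(OCc2ccccc2)c2c(=O)cc(-c3ccc(OCc4ccccc4)c([C@@H](C(=O)N(C)OC)[C@H](O)c4ccc(OCc5ccccc5)cc4)c3)oc2c1 | intermediate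
14 | 3,5-bis(benzyloxy)phenol | Oc1cc(OCc2ccccc2)cc(OCc2ccccc2)c1 | starting material
15 | 3,5-bis(benzyloxy)-2-iodophenol | Oc1cc(OCc2ccccc2)cc(OCc2ccccc2)c1I | intermediate
16 | 3,5-bis(benzyloxy)-2-iodophenyl trifluoromethanesulfonate | O=S(=O)(Oc1cc(OCc2ccccc2)cc(OCc2ccccc2)c1I)C(F)(F)F | intermediate
17 | lithium alkoxide of 13 | COc1cc(OCc2ccccc2)c2c(=O)cc(-c3ccc(OCc4ccccc4)c([C@@H](C(=O)N(C)OC)[C@H](O[Li])c4ccc(OCc5ccccc5)cc4)c3)oc2c1 | intermediate
18 | 3,5-bis(benzyloxy)-2-lithiophenyl trifluoromethanesulfonate | O=S(=O)(Oc1cc(OCc2ccccc2)cc(OCc2ccccc2)c1[Li])C(F)(F)F | intermediate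
19 | 3,5-bis(benzyloxy)benzyne (triple bond C1–C2) | C1#CC(OCc2ccccc2)=CC(OCc2ccccc2)=C1 | intermediate
20 | aryllithium from O-addition of 17 to 19: the 3,5-bis(benzyloxy)-2-lithiophenyl ether of 13 | COc1cc(OCc2ccccc2)c2c(=O)cc(-c3ccc(OCc4ccccc4)c([C@@H](C(=O)N(C)OC)[C@H](Oc4cc(OCc5ccccc5)cc(OCc5ccccc5)c4[Li])c4ccc(OCc5ccccc5)cc4)c3)oc2c1 | intermediate
21 | tetrahedral adduct: the chromane of 22 with OLi and N(OMe)Me at C4 in place of the carbonyl oxygen (C4 configuration open) | COc1cc(OCc2ccccc2)c2c(=O)cc(-c3ccc(OCc4ccccc4)c([C@H]4C(O[Li])(N(C)OC)c5c(OCc6ccccc6)cc(OCc6ccccc6)cc5O[C@@H]4c4ccc(OCc5ccccc5)cc4)c3)oc2c1 | intermediate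
22 | (2S,3R)-5,7-bis(benzyloxy)-3-[2-(benzyloxy)-5-(5-(benzyloxy)-7-methoxy-4-oxo-4H-chromen-2-yl)phenyl]-2-[4-(benzyloxy)phenyl]chroman-4-one | COc1cc(OCc2ccccc2)c2c(=O)cc(-c3ccc(OCc4ccccc4)c([C@H]4C(=O)c5c(OCc6ccccc6)cc(OCc6ccccc6)cc5O[C@@H]4c4ccc(OCc5ccccc5)cc4)c3)oc2c1 | intermediate
23 | (2S,3R)-5,7-dihydroxy-3-[2-hydroxy-5-(5-hydroxy-7-methoxy-4-oxo-4H-chromen-2-yl)phenyl]-2-(4-hydroxyphenyl)chroman-4-one | COc1cc(O)c2c(=O)cc(-c3ccc(O)c([C@H]4C(=O)c5c(O)cc(O)cc5O[C@@H]4c4ccc(O)cc4)c3)oc2c1 | target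

Total step count: 10. Longest linear sequence: 8 (steps 1, 2, 3, 4, 5, 6, 9, 10).

Steps most likely to fail

1. Step 9.
- What may go wrong: the alkoxide may fragment by retro-aldol cleavage before it meets the aryne. The aggregated lithium alkoxide may add so slowly that the aryne is consumed by n-BuLi or by itself. The aryllithium may also be protonated before it reaches the amide.
- Fallback: it uses only known chemistry, sets out from 5 (and uses 15) and comes back at 22. It closes ring C in two stages, acylation first and then C2–O1 closure by a Mitsunobu reaction with inversion, so the carbinol is made with the opposite configuration.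
- Bromide 5 is coupled under the conditions of step 4 with (R)-3-acetyl-4-benzyloxazolidin-2-one to give the imide of the enantiomeric auxiliary F1.
- A dibutylboron Evans syn aldol reaction (Bu2BOTf, i-Pr2NEt, CH2Cl2, –78 °C) with 10 should give the (2R,3R)-syn aldol F2.
- Transamination as in step 6 gives the (2R,3R)-Weinreb amide F3.
- Iodophenol 15 and two equivalents of n-BuLi at –78 °C give the O,C-dilithio reagent F4. An excess of it takes the hydroxyl proton of F3 and adds to the amide, giving after quench the 2-hydroxyaryl ketone F5.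
- PPh3 and DIAD in THF at 0 °C then close the ring by SN2 attack of the phenol at the benzylic carbinol. This turns 3R into the 2S centre of 22 while C3 stays R.

2. Step 5.
- What may go wrong: facial or anti/syn selectivity may be poor with the bulky ortho-substituted arylacetyl imide. The acidic α-aryl centre may epimerise under Et3N. The flavone carbonyl may also sequester the magnesium catalyst.
- Fallback: it sets out from 9 and comes back at 22. It fixes only the carbinol centre in the aldol step and leaves C3 to thermodynamic control.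
- The dibutylboron Z-enolate of 9 (Bu2BOTf, i-Pr2NEt, CH2Cl2, –78 °C) and 10 should give, through a Zimmerman–Traxler chair, the (2S,3S)-syn aldol F6.
- Transamination as in step 6 gives the (2S,3S)-Weinreb amide F7.
- The annulation of step 9 gives the cis-(2S,3S)-chromanone F8.
- Catalytic DBU in CH2Cl2 at rt should equilibrate C3 through the enolate to the diequatorial trans isomer 22.

3. Step 4.
- What may go wrong: the imide enolate may decompose by loss of the auxiliary on warming. The more acidic product may protonate the zinc enolate. A second arylation may also occur.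
- Fallback: it sets out from 5 and comes back at 9. It arylates a simple ester enolate and installs the auxiliary afterwards.
- Bromide 5 and the commercial Reformatsky reagent BrZnCH2CO2t-Bu with Pd(dba)2 and P(t-Bu)3 in THF give the tert-butyl arylacetate F9.
- CF3CO2H in CH2Cl2 gives the arylacetic acid F10.
- Pivaloyl chloride and Et3N give the mixed pivalic anhydride F11, which acylates lithiated (S)-4-benzyloxazolidin-2-one to give 9.

Further compounds
F1 | step 9 | (R)-4-benzyl-3-{[2-(benzyloxy)-5-(5-(benzyloxy)-7-methoxy-4-oxo-4H-chromen-2-yl)phenyl]acetyl}oxazolidin-2-one | COc1cc(OCc2ccccc2)c2c(=O)cc(-c3ccc(OCc4ccccc4)c(CC(=O)N4C(=O)OC[C@H]4Cc4ccccc4)c3)oc2c1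
F2 | step 9 | (R)-4-benzyl-3-{(2R,3R)-2-(Ar1)-3-[4-(benzyloxy)phenyl]-3-hydroxypropanoyl}oxazolidin-2-one (syn aldol) | COc1cc(OCc2ccccc2)c2c(=O)cc(-c3ccc(OCc4ccccc4)c([C@@H](C(=O)N4C(=O)OC[C@H]4Cc4ccccc4)[C@@H](O)c4ccc(OCc5ccccc5)cc4)c3)oc2c1
F3 | step 9 | (2R,3R)-2-(Ar1)-3-[4-(benzyloxy)phenyl]-3-hydroxy-N-methoxy-N-methylpropanamide | COc1cc(OCc2ccccc2)c2c(=O)cc(-c3ccc(OCc4ccccc4)c([C@@H](C(=O)N(C)OC)[C@@H](O)c4ccc(OCc5ccccc5)cc4)c3)oc2c1
F4 | step 9 | lithium 3,5-bis(benzyloxy)-2-lithiophenoxide | [Li]Oc1cc(OCc2ccccc2)cc(OCc2ccccc2)c1[Li]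
F5 | step 9 | (2R,3R)-1-[2,4-bis(benzyloxy)-6-hydroxyphenyl]-2-(Ar1)-3-[4-(benzyloxy)phenyl]-3-hydroxypropan-1-one | COc1cc(OCc2ccccc2)c2c(=O)cc(-c3ccc(OCc4ccccc4)c([C@@H](C(=O)c4c(O)cc(OCc5ccccc5)cc4OCc4ccccc4)[C@@H](O)c4ccc(OCc5ccccc5)cc4)c3)oc2c1
F6 | step 5 | (S)-4-benzyl-3-{(2S,3S)-2-(Ar1)-3-[4-(benzyloxy)phenyl]-3-hydroxypropanoyl}oxazolidin-2-one (syn aldol) | COc1cc(OCc2ccccc2)c2c(=O)cc(-c3ccc(OCc4ccccc4)c([C@H](C(=O)N4C(=O)OC[C@@H]4Cc4ccccc4)[C@H](O)c4ccc(OCc5ccccc5)cc4)c3)oc2c1
F7 | step 5 | (2S,3S)-2-(Ar1)-3-[4-(benzyloxy)phenyl]-3-hydroxy-N-methoxy-N-methylpropanamide | COc1cc(OCc2ccccc2)c2c(=O)cc(-c3ccc(OCc4ccccc4)c([C@H](C(=O)N(C)OC)[C@H](O)c4ccc(OCc5ccccc5)cc4)c3)oc2c1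
F8 | step 5 | (2S,3S)-5,7-bis(benzyloxy)-3-(Ar1)-2-[4-(benzyloxy)phenyl]chroman-4-one (cis) | COc1cc(OCc2ccccc2)c2c(=O)cc(-c3ccc(OCc4ccccc4)c([C@@H]4C(=O)c5c(OCc6ccccc6)cc(OCc6ccccc6)cc5O[C@@H]4c4ccc(OCc5ccccc5)cc4)c3)oc2c1
F9 | step 4 | tert-butyl (Ar1)acetate | COc1cc(OCc2ccccc2)c2c(=O)cc(-c3ccc(OCc4ccccc4)c(CC(=O)OC(C)(C)C)c3)oc2c1
F10 | step 4 | (Ar1)acetic acid | COc1cc(OCc2ccccc2)c2c(=O)cc(-c3ccc(OCc4ccccc4)c(CC(=O)O)c3)oc2c1
F11 | step 4 | (Ar1)acetic pivalic anhydride | COc1cc(OCc2ccccc2)c2c(=O)cc(-c3ccc(OCc4ccccc4)c(CC(=O)OC(=O)C(C)(C)C)c3)oc2c1
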